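**Plan**
- Retrosynthesis: the phenol of ring C is unmasked last; the C3–C3a bond of the 2,3-dihydrobenzofuran is cut (ring B opened), then the O1–C2 aryl allyl ether bond, which leaves a ring A iodophenol and a ring C cinnamyl carbonate.
- Enabling feature: C3 carries only a methyl group and is bonded to C3a of ring A, so C3 and its methyl are the two carbons of a vinyl group on C2, and C3a can be an aryl radical generated from an iodide ortho to O1.
- Forward: ring C carbonate from syringaldehyde (steps 1–4) and ring A (E)-propenyl iodophenol from 5-iodovanillin (steps 5–6) are joined through O1–C2 (step 7); ring B then closes by radical cyclisation (step 8) and the silyl ether is removed (step 9).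
- Stereochemistry: C2 (S) comes from ligand control in an iridium-catalysed allylic etherification; C3 (S, trans to the ring C aryl group) comes from 1,2-induction by C2 in the ring closure; the (E)-propenyl geometry comes from thermodynamic equilibration.

Key step: step 8

Assumption: the (Sa,Sc,Sc) enantiomer of the phosphoramidite is taken to give the (S) allylic ether, in line with the usual sense of induction of this ligand class with cinnamyl carbonates and heteroatom nucleophiles; the mirror-image ligand would be used if the opposite sense were found.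

**Step 1**
Reactants: 1 syringaldehyde (4-hydroxy-3,5-dimethoxybenzaldehyde)
Product: 2 4-[(tert-butyldimethylsilyl)oxy]-3,5-dimethoxybenzaldehyde
Conditions: TBSCl (1.3 equiv), imidazole (2.5 equiv), DMF, rt
Reagents that add atoms: tert-butyldimethylsilyl chloride, CC(C)(C)[Si](C)(C)Cl
Why: Imidazole-promoted silylation of a phenol; the acidic phenol should silylate even between two methoxy groups, and the mask keeps it from quenching i-Bu2AlH in step 3 and from competing as an oxygen nucleophile in step 7.

**Step 2**
Reactants: 2 4-[(tert-butyldimethylsilyl)oxy]-3,5-dimethoxybenzaldehyde; 3 triethyl phosphonoacetate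
Product: 5 ethyl (2E)-3-{4-[(tert-butyldimethylsilyl)oxy]-3,5-dimethoxyphenyl}prop-2-enoate, via sodium phosphonate 4 (not isolated)
Conditions: NaH (1.2 equiv), 3 (1.25 equiv), THF, 0 °C; then 2, 0 °C to rt
Reagents that add atoms: sodium hydride, [Na+].[H-] (sodium of intermediate 4 only)
Why: Horner–Wadsworth–Emmons olefination, in which the stabilised phosphonate carbanion adds reversibly to the aryl aldehyde and the adduct leading to the (E)-cinnamate collapses fastest; no stereocentre is formed and the aryl silyl ether is inert to the non-nucleophilic base.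

**Step 3**
Reactants: 5 ethyl (2E)-3-{4-[(tert-butyldimethylsilyl)oxy]-3,5-dimethoxyphenyl}prop-2-enoate
Product: 6 (2E)-3-{4-[(tert-butyldimethylsilyl)oxy]-3,5-dimethoxyphenyl}prop-2-en-1-ol
Conditions: i-Bu2AlH (2.5 equiv), CH2Cl2, −78 °C; aq. KNaC4H4O6 (potassium sodium tartrate) work-up
Reagents that add atoms: none
Why: 1,2-Reduction of an α,β-unsaturated ester with i-Bu2AlH at low temperature should stop at the allylic alcohol and leave the alkene and the aryl silyl ether untouched.

**Step 4**
Reactants: 6 (2E)-3-{4-[(tert-butyldimethylsilyl)oxy]-3,5-dimethoxyphenyl}prop-2-en-1-ol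
Product: 7 (2E)-3-{4-[(tert-butyldimethylsilyl)oxy]-3,5-dimethoxyphenyl}prop-2-en-1-yl methyl carbonate
Conditions: ClCO2Me (1.5 equiv), pyridine (3 equiv), CH2Cl2, 0 °C
Reagents that add atoms: methyl chloroformate, COC(=O)Cl
Why: O-Acylation of the primary allylic alcohol with a chloroformate (carbonate formation) installs the leaving group needed for the allyl–iridium chemistry, and pyridine takes up the HCl so that the electron-rich cinnamyl system is not ionised.

**Step 5**
Reactants: 8 5-iodovanillin (4-hydroxy-3-iodo-5-methoxybenzaldehyde)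
Product: 10 2-iodo-6-methoxy-4-(prop-1-en-1-yl)phenol as a Z/E mixture, via sodium phenoxide 9 (not isolated)
Conditions: EtPPh3Br (1.6 equiv), NaN(SiMe3)2 (2.7 equiv), THF, 0 °C; then 8, 0 °C to rt; aq. NH4Cl
Reagents that add atoms: ethyltriphenylphosphonium bromide, CC[P+](c1ccccc1)(c1ccccc1)c1ccccc1.[Br-]; NaN(SiMe3)2, [Na+].C[Si](C)(C)[N-][Si](C)(C)C (sodium of intermediate 9 only)
Why: Wittig olefination with a non-stabilised ylide, in which the surplus base turns the phenol into phenoxide 9 whose aldehyde is still electrophilic enough for the reactive ethylidene ylide; kinetic collapse of the oxaphosphetane should give a Z-rich mixture, and the geometry is corrected in step 6.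

**Step 6**
Reactants: 10 2-iodo-6-methoxy-4-(prop-1-en-1-yl)phenol as a Z/E mixture
Product: 11 2-iodo-6-methoxy-4-[(1E)-prop-1-en-1-yl]phenol
Conditions: PdCl2(MeCN)2 (5 mol %), CH2Cl2, rt
Reagents that add atoms: none
Why: Palladium-catalysed Z to E isomerisation of a β-methylstyrene, in which reversible coordination and addition–elimination at divalent palladium should funnel both isomers to the thermodynamically preferred E alkene; the aryl iodide is inert because no zerovalent palladium is generated.

**Step 7**
Reactants: 11 2-iodo-6-methoxy-4-[(1E)-prop-1-en-1-yl]phenol; 7 (2E)-3-{4-[(tert-butyldimethylsilyl)oxy]-3,5-dimethoxyphenyl}prop-2-en-1-yl methyl carbonate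
Product: 13 2-{[(1S)-1-{4-[(tert-butyldimethylsilyl)oxy]-3,5-dimethoxyphenyl}prop-2-en-1-yl]oxy}-1-iodo-3-methoxy-5-[(1E)-prop-1-en-1-yl]benzene, via lithium aryloxide 12 (not isolated)
Conditions: 11 (1.5 equiv), LiN(SiMe3)2 (1.45 equiv), THF, 0 °C; then 7 (1.0 equiv), [Ir(cod)Cl]2 (2 mol %), (Sa,Sc,Sc)-O,O′-(1,1′-binaphthyl-2,2′-diyl)-N,N-bis(1-phenylethyl)phosphoramidite (4 mol %), catalyst pre-activated with n-PrNH2, THF, rt to 50 °C; aq. NH4Cl
Reagents that add atoms: LiN(SiMe3)2, [Li+].C[Si](C)(C)[N-][Si](C)(C)C (lithium of intermediate 12 only)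
Why: Iridium-catalysed asymmetric allylic etherification, in which the cyclometalated iridium–phosphoramidite complex ionises carbonate 7 and aryloxide 12 attacks the allyl ligand from outside at the aryl-substituted terminus (the branched selectivity typical of iridium, reinforced by the electron-rich aryl group) on the face dictated by the (Sa,Sc,Sc) ligand, which sets the future C2 as (S).

**Step 8**
Reactants: 13 2-{[(1S)-1-{4-[(tert-butyldimethylsilyl)oxy]-3,5-dimethoxyphenyl}prop-2-en-1-yl]oxy}-1-iodo-3-methoxy-5-[(1E)-prop-1-en-1-yl]benzene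
Product: 14 tert-butyl{2,6-dimethoxy-4-[(2S,3S)-7-methoxy-3-methyl-5-[(1E)-prop-1-en-1-yl]-2,3-dihydro-1-benzofuran-2-yl]phenoxy}dimethylsilane
Conditions: Bu3SnH (1.3 equiv), Et3B (0.3 equiv), trace air, toluene (0.05 M), 0 °C to rt; aq. KF work-up
Reagents that add atoms: none
Why: Ethyl radicals from Et3B and oxygen start a tin hydride chain in which Bu3Sn• takes the iodine atom from C3a of 13, the resulting σ aryl radical adds to the internal carbon of the vinyl group on C2 to form the C3–C3a bond, and the primary radical so formed takes hydrogen from Bu3SnH to become the C3 methyl group and to return Bu3Sn•. The closest known reaction type is the tin hydride mediated cyclisation of 2-halophenyl allyl ethers to 3-methyl-2,3-dihydrobenzofurans. Ring B closes in the 5-exo-trig mode. The new stereocentre C3 is controlled by the existing (S) centre C2 (1,2-induction): in the chair-like transition state the ring C aryl group on C2 sits pseudo-equatorial, so the forming CH2 radical is placed trans to it and C3 should become (S). The step needs 5-exo over 6-endo closure, which the short tether and the better overlap at the nearer alkene carbon secure; trans over cis selectivity, which the bulky aryl group on C2 and the low temperature secure; and an untouched (E)-propenyl group, which is secured because iodine abstraction and ring closure are very fast while addition to a 1,2-disubstituted styrene is slow and reversible. C2 never becomes a radical or an ion under these neutral conditions, so the configuration set in step 7 should be carried through.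

**Step 9**
Reactants: 14 tert-butyl{2,6-dimethoxy-4-[(2S,3S)-7-methoxy-3-methyl-5-[(1E)-prop-1-en-1-yl]-2,3-dihydro-1-benzofuran-2-yl]phenoxy}dimethylsilane
Product: 15 odoratisol A, 2,6-dimethoxy-4-[(2S,3S)-7-methoxy-3-methyl-5-[(1E)-prop-1-en-1-yl]-2,3-dihydro-1-benzofuran-2-yl]phenol
Conditions: Bu4NF (1.2 equiv), AcOH (1.2 equiv), THF, 0 °C
Reagents that add atoms: none
Why: Fluoride-induced desilylation of an aryl silyl ether, driven by the strong Si–F bond, with acetic acid buffering the phenoxide so that neither stereocentre nor the propenyl group is exposed to base.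

**Compound list**
1 | syringaldehyde (4-hydroxy-3,5-dimethoxybenzaldehyde) | COc1cc(C=O)cc(OC)c1O | starting material
2 | 4-[(tert-butyldimethylsilyl)oxy]-3,5-dimethoxybenzaldehyde | COc1cc(C=O)cc(OC)c1O[Si](C)(C)C(C)(C)C | intermediate
3 | triethyl phosphonoacetate | CCOC(=O)CP(=O)(OCC)OCC | starting material
4 | sodium salt of triethyl phosphonoacetate (phosphonate carbanion) | [Na+].CCOC(=O)[CH-]P(=O)(OCC)OCC | intermediate (not isolated)
5 | ethyl (2E)-3-{4-[(tert-butyldimethylsilyl)oxy]-3,5-dimethoxyphenyl}prop-2-enoate | CCOC(=O)/C=C/c1cc(OC)c(O[Si](C)(C)C(C)(C)C)c(OC)c1 | intermediate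
6 | (2E)-3-{4-[(tert-butyldimethylsilyl)oxy]-3,5-dimethoxyphenyl}prop-2-en-1-ol | OC/C=C/c1cc(OC)c(O[Si](C)(C)C(C)(C)C)c(OC)c1 | intermediate
7 | (2E)-3-{4-[(tert-butyldimethylsilyl)oxy]-3,5-dimethoxyphenyl}prop-2-en-1-yl methyl carbonate | COC(=O)OC/C=C/c1cc(OC)c(O[Si](C)(C)C(C)(C)C)c(OC)c1 | intermediate
8 | 5-iodovanillin (4-hydroxy-3-iodo-5-methoxybenzaldehyde) | COc1cc(C=O)cc(I)c1O | starting material
9 | sodium 4-formyl-2-iodo-6-methoxyphenolate | [Na+].[O-]c1c(I)cc(C=O)cc1OC | intermediate (not isolated)
10 | 2-iodo-6-methoxy-4-(prop-1-en-1-yl)phenol, Z/E mixture (alkene geometry left undefined on purpose) | CC=Cc1cc(OC)c(O)c(I)c1 | intermediate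
11 | 2-iodo-6-methoxy-4-[(1E)-prop-1-en-1-yl]phenol | C/C=C/c1cc(OC)c(O)c(I)c1 | intermediate
12 | lithium 2-iodo-6-methoxy-4-[(1E)-prop-1-en-1-yl]phenolate | [Li+].C/C=C/c1cc(OC)c([O-])c(I)c1 | intermediate (not isolated)
13 | 2-{[(1S)-1-{4-[(tert-butyldimethylsilyl)oxy]-3,5-dimethoxyphenyl}prop-2-en-1-yl]oxy}-1-iodo-3-methoxy-5-[(1E)-prop-1-en-1-yl]benzene | C/C=C/c1cc(OC)c(O[C@@H](C=C)c2cc(OC)c(O[Si](C)(C)C(C)(C)C)c(OC)c2)c(I)c1 | intermediate
14 | odoratisol A tert-butyldimethylsilyl ether, (2S,3S) | C/C=C/c1cc(OC)c2c(c1)[C@H](C)[C@@H](c1cc(OC)c(O[Si](C)(C)C(C)(C)C)c(OC)c1)O2 | intermediate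
15 | odoratisol A, (2S,3S) | C/C=C/c1cc(OC)c2c(c1)[C@H](C)[C@@H](c1cc(OC)c(O)c(OC)c1)O2 | target

**Total step count:** 9 steps.
**Longest linear sequence:** 7 steps (steps 1, 2, 3, 4, 7, 8, 9 from syringaldehyde); the ring A branch (steps 5 and 6) joins at step 7.

**Steps most likely to fail**

Step 7. The doubly ortho-substituted aryloxide may attack the allyl–iridium intermediate only slowly, so that the branched ether re-ionises, drifts toward the linear isomer and loses enantiopurity, or the silyl group migrates to the phenoxide. The fallback sets out from carbonate 7 and phenol 11 and comes back at 13. It gives the iridium step a small oxygen nucleophile and makes the aryl–oxygen bond by SN2 displacement. Carbonate 7 would undergo iridium-catalysed allylic hydroxylation with KHCO3 as the hydroxide equivalent, [Ir(cod)Cl]2 and the mirror-image (Ra,Rc,Rc) phosphoramidite in THF, to give (1R)-1-{4-[(tert-butyldimethylsilyl)oxy]-3,5-dimethoxyphenyl}prop-2-en-1-ol F1. Mitsunobu etherification of this alcohol with phenol 11 (PPh3, diisopropyl azodicarboxylate, toluene, 0 °C) should then proceed with inversion to give 13.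

Step 8. Stannyl and alkyl radicals may engage the styrene-type propenyl group (reversible addition with loss of E geometry, hydrostannation, oligomerisation), which would lower yield and geometric purity. The fallback sets out from sodium phenoxide 9 (made from 8 with NaN(SiMe3)2) and carbonate 7 and comes back at 14. It carries an aldehyde through the ring closure in place of the alkene. Etherification of 9 with 7 under the catalyst system of step 7 should give 4-{[(1S)-1-{4-[(tert-butyldimethylsilyl)oxy]-3,5-dimethoxyphenyl}prop-2-en-1-yl]oxy}-3-iodo-5-methoxybenzaldehyde F2. The same Bu3SnH/Et3B cyclisation should give (2S,3S)-2-{4-[(tert-butyldimethylsilyl)oxy]-3,5-dimethoxyphenyl}-7-methoxy-3-methyl-2,3-dihydro-1-benzofuran-5-carbaldehyde F3. A Julia–Kocienski olefination with 5-(ethylsulfonyl)-1-phenyl-1H-tetrazole and KN(SiMe3)2 in DME at −60 °C would then install the (E)-propenyl group and deliver 14.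

Step 5. Olefination of the phenoxide-deactivated aldehyde may stall, and the later equilibration may leave Z isomer that would be carried into the final product. The fallback sets out from 5-iodovanillin 8 and comes back at 11, bypassing 9, 10 and step 6. Silylation of 8 (TBSCl, imidazole, DMF) would give 4-[(tert-butyldimethylsilyl)oxy]-3-iodo-5-methoxybenzaldehyde F4. An E-selective Julia–Kocienski olefination with 5-(ethylsulfonyl)-1-phenyl-1H-tetrazole and KN(SiMe3)2 (DME, −60 °C) would give tert-butyl{2-iodo-6-methoxy-4-[(1E)-prop-1-en-1-yl]phenoxy}dimethylsilane F5. Desilylation with Bu4NF and AcOH in THF would return phenol 11.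

**Further compounds**
F1 | step 7 | (1R)-1-{4-[(tert-butyldimethylsilyl)oxy]-3,5-dimethoxyphenyl}prop-2-en-1-ol | O[C@H](C=C)c1cc(OC)c(O[Si](C)(C)C(C)(C)C)c(OC)c1
F2 | step 8 | 4-{[(1S)-1-{4-[(tert-butyldimethylsilyl)oxy]-3,5-dimethoxyphenyl}prop-2-en-1-yl]oxy}-3-iodo-5-methoxybenzaldehyde | O=Cc1cc(OC)c(O[C@@H](C=C)c2cc(OC)c(O[Si](C)(C)C(C)(C)C)c(OC)c2)c(I)c1
F3 | step 8 | (2S,3S)-2-{4-[(tert-butyldimethylsilyl)oxy]-3,5-dimethoxyphenyl}-7-methoxy-3-methyl-2,3-dihydro-1-benzofuran-5-carbaldehyde | O=Cc1cc(OC)c2c(c1)[C@H](C)[C@@H](c1cc(OC)c(O[Si](C)(C)C(C)(C)C)c(OC)c1)O2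
F4 | step 5 | 4-[(tert-butyldimethylsilyl)oxy]-3-iodo-5-methoxybenzaldehyde | COc1cc(C=O)cc(I)c1O[Si](C)(C)C(C)(C)C
F5 | step 5 | tert-butyl{2-iodo-6-methoxy-4-[(1E)-prop-1-en-1-yl]phenoxy}dimethylsilane | C/C=C/c1cc(OC)c(O[Si](C)(C)C(C)(C)C)c(I)c1
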